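**Retrosynthetic overview**
- The target comes from the (1(10)E,4E)-germacradienolide by a late double epoxidation; the C8 ester comes from the C8 alcohol and a silyl-protected 2-(hydroxymethyl)acrylic acid.
- The ten-membered ring is closed at C7–C8 by an intramolecular Nozaki–Hiyama–Kishi addition of a 4-iodobutenolide (C7 as a β-acyl vinyl anion equivalent) to a C8 aldehyde.
- The iodobutenolide comes from a γ-hydroxy ynoate, iodide and formaldehyde (C7–I, C11–C13 and the O6–C12 lactone in one operation); the ynoate comes from an enal and methyl propiolate (C6–C7, sets C6).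
- The chain comes from geranyl acetate: SeO2 oxidation of the (E)-methyl group and Wittig methylenation give a terminal diene, a masked C8 aldehyde released by hydroboration–oxidation.
- Ring order: butenolide, then the ten-membered carbocycle, then the two oxiranes.

Assumption: atom labels follow germacrane numbering (C12 lactone carbonyl, C13 acetoxymethyl carbon), and the SMILES is read as the (1R,4R,5R,6S,8S,10R) isomer.

**Step 1**
Reactants: 1 geranyl acetate
Product: 2 (2E,6E)-3,7-dimethyl-8-oxoocta-2,6-dien-1-yl acetate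
Conditions: SeO2 (1.2 equiv), 95% EtOH, reflux
Reagents that add atoms: selenium dioxide, O=[Se]=O
Why: Riley allylic oxidation (ene reaction, then [2,3]-sigmatropic shift) attacks only the (E)-methyl group of the terminal trisubstituted olefin, the 2,3-olefin being deactivated by the allylic acetate, and gives the (E)-enal; no stereocentre is formed.

**Step 2**
Reactants: 2 (2E,6E)-3,7-dimethyl-8-oxoocta-2,6-dien-1-yl acetate
Product: 4 (2E,6E)-3,7-dimethylnona-2,6,8-trien-1-ol, via triene acetate 3 (not isolated)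
Conditions: Ph3PCH3Br, KOt-Bu, THF, 0 °C; add 2, −78 → 0 °C; then MeOH, K2CO3 (cat.), rt
Reagents that add atoms: methyltriphenylphosphonium bromide, C[P+](c1ccccc1)(c1ccccc1)c1ccccc1.[Br-]
Why: Wittig methylenation turns the enal into a terminal 1,3-diene (the ylide carbon becomes C8, a masked aldehyde), and base-catalysed transesterification in the same pot frees the allylic alcohol; the 6E geometry is untouched.

**Step 3**
Reactants: 4 (2E,6E)-3,7-dimethylnona-2,6,8-trien-1-ol
Product: 5 (2E,6E)-3,7-dimethylnona-2,6,8-trienal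
Conditions: MnO2 (15 equiv), CH2Cl2, rt
Reagents that add atoms: none
Why: MnO2 oxidation is selective for the primary allylic alcohol and gives the enal without E/Z isomerisation.

**Step 4**
Reactants: 5 (2E,6E)-3,7-dimethylnona-2,6,8-trienal; 6 methyl propiolate
Product: 7 methyl (4R,5E,9E)-4-hydroxy-6,10-dimethyldodeca-5,9,11-trien-2-ynoate
Conditions: 6 (3 equiv), Me2Zn (3 equiv), ProPhenol ligand (20 mol%; the enantiomer that directs Si-face addition), Ph3PO (40 mol%), toluene, 4 °C
Reagents that add atoms: none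
Why: Trost zinc–ProPhenol asymmetric alkynylation adds the zinc acetylide 1,2 to the enal under ligand control and sets C6 as the 4R carbinol, already in the spatial arrangement of the target (the antipodal ligand gives 4S).

**Step 5**
Reactants: 7 methyl (4R,5E,9E)-4-hydroxy-6,10-dimethyldodeca-5,9,11-trien-2-ynoate
Product: 9 [(5R)-4-iodo-5-[(1E,5E)-2,6-dimethylocta-1,5,7-trien-1-yl]-2-oxo-2,5-dihydrofuran-3-yl]methyl acetate, via hydroxymethyl iodobutenolide 8 (not isolated)
Conditions: i-PrMgCl (1.0 equiv), CH2Cl2/THF, −78 °C; MgI2 (1.5 equiv), CH2O (gas, from cracked paraformaldehyde), −78 → 0 °C; then Ac2O, DMAP (cat.), 0 °C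
Reagents that add atoms: magnesium iodide, [Mg+2].[I-].[I-]; formaldehyde, C=O; acetic anhydride, CC(=O)OC(C)=O
Why: Proposed new method: an iodo-aldol (β-iodo Morita–Baylis–Hillman) reaction run on a γ-oxido internal ynoate with formaldehyde and ending in lactonization — MgI2 activates the ester and delivers iodide to C7, the resulting magnesium allenolate is hydroxymethylated at C11 by CH2O preferentially syn to the small iodine, the C6 alkoxide then lies cis to the ester and closes the butenolide (other alkene isomers can equilibrate by reversible iodide addition–elimination and only this one can lactonize), and Ac2O caps the primary alkoxide; the closest known reactions are the MgI2- or Et2AlI-promoted coupling of propiolates, iodide and aldehydes to (Z)-β-iodo Baylis–Hillman esters and the lactonization of γ-hydroxy enoates; C6 is not touched.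

**Step 6**
Reactants: 9 [(5R)-4-iodo-5-[(1E,5E)-2,6-dimethylocta-1,5,7-trien-1-yl]-2-oxo-2,5-dihydrofuran-3-yl]methyl acetate
Product: 11 [(5R)-5-[(1E,5E)-2,6-dimethyl-8-oxoocta-1,5-dien-1-yl]-4-iodo-2-oxo-2,5-dihydrofuran-3-yl]methyl acetate, via alkylborane 10 (not isolated)
Conditions: 9-BBN (1.3 equiv), THF, 0 °C → rt; then NMO (8 equiv), (n-Pr4N)RuO4 (5 mol%), 4 Å MS, CH2Cl2, rt → 40 °C
Reagents that add atoms: N-methylmorpholine N-oxide, C[N+]1([O-])CCOCC1
Why: Anti-Markovnikov hydroboration by 9-BBN takes only the monosubstituted terminus of the diene (tri- and tetrasubstituted olefins, lactone and acetate are inert), and amine-oxide oxidation of the C–B bonds followed by Ley–Griffith oxidation gives the β,γ-unsaturated aldehyde under neutral conditions; no stereocentre is formed and the C10=C1 E geometry is kept.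

**Step 7**
Reactants: 11 [(5R)-5-[(1E,5E)-2,6-dimethyl-8-oxoocta-1,5-dien-1-yl]-4-iodo-2-oxo-2,5-dihydrofuran-3-yl]methyl acetate
Product: 13 [(4S,6E,10E,11aR)-4-hydroxy-6,10-dimethyl-2-oxo-2,4,5,8,9,11a-hexahydrocyclodeca[b]furan-3-yl]methyl acetate, via vinylchromium dichloride 12 (not isolated)
Conditions: CrCl2 (8 equiv), NiCl2 (2 mol% of the CrCl2), DMSO/THF 3:1, rt, syringe-pump addition of 11 to 2 mM
Reagents that add atoms: none
Why: Intramolecular Nozaki–Hiyama–Kishi reaction: zerovalent nickel inserts into the C7–I bond and transmetalates to trivalent chromium, and the C4-chromio butenolide acts as a β-acyl vinyl anion equivalent (the β-carbon of an enoate, normally an acceptor, attacks the aldehyde carbon, another acceptor), closing the ten-membered ring at C7–C8 while tolerating lactone, acetate and the enolizable aldehyde; C8 is set under macrocyclic substrate control, and the 8S carbinol (oxygen on the same face as the lactone oxygen) is expected but not secured.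

**Step 8**
Reactants: 14 methyl 2-(hydroxymethyl)acrylate
Product: 15 methyl 2-{[(tert-butyldimethylsilyl)oxy]methyl}acrylate
Conditions: TBSCl, imidazole, DMF, 0 °C → rt
Reagents that add atoms: tert-butyldimethylsilyl chloride, CC(C)(C)[Si](C)(C)Cl
Why: Standard silylation of the primary alcohol protects it from self-esterification in the coupling step.

**Step 9**
Reactants: 15 methyl 2-{[(tert-butyldimethylsilyl)oxy]methyl}acrylate
Product: 16 2-{[(tert-butyldimethylsilyl)oxy]methyl}acrylic acid
Conditions: LiOH, THF/H2O, 0 °C → rt; then 1 M HCl to pH 3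
Reagents that add atoms: lithium hydroxide, [Li+].[OH-]
Why: Saponification of the methyl ester; the primary TBS ether survives aqueous LiOH.

**Step 10**
Reactants: 13 [(4S,6E,10E,11aR)-4-hydroxy-6,10-dimethyl-2-oxo-2,4,5,8,9,11a-hexahydrocyclodeca[b]furan-3-yl]methyl acetate; 16 2-{[(tert-butyldimethylsilyl)oxy]methyl}acrylic acid
Product: 17 (4S,6E,10E,11aR)-3-(acetoxymethyl)-6,10-dimethyl-2-oxo-2,4,5,8,9,11a-hexahydrocyclodeca[b]furan-4-yl 2-{[(tert-butyldimethylsilyl)oxy]methyl}prop-2-enoate
Conditions: 16 (1.5 equiv), EDC·HCl, DMAP, CH2Cl2, 0 °C → rt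
Reagents that add atoms: none
Why: Steglich esterification acylates the C8 hydroxyl with retention of configuration.

**Step 11**
Reactants: 17 (the silyl-protected ester)
Product: 18 (4S,6E,10E,11aR)-3-(acetoxymethyl)-6,10-dimethyl-2-oxo-2,4,5,8,9,11a-hexahydrocyclodeca[b]furan-4-yl 2-(hydroxymethyl)prop-2-enoate
Conditions: HF·pyridine, pyridine, THF, 0 °C
Reagents that add atoms: none
Why: Fluoride-mediated desilylation is done before the acid-sensitive oxiranes are introduced; esters, lactone and olefins are unaffected.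

**Step 12**
Reactants: 18 (the dienyl hydroxy ester)
Product: 19 target CNP0282791.1, (1R,4R,5R,6S,8S,10R)-13-acetoxy-1,10:4,5-diepoxy-8-[2-(hydroxymethyl)acryloyloxy]germacr-7(11)-en-12,6-olide
Conditions: mCPBA (2.6 equiv), NaHCO3 (solid buffer), CH2Cl2, 0 °C → rt
Reagents that add atoms: 3-chloroperoxybenzoic acid, O=C(OO)c1cccc(Cl)c1
Why: Prilezhaev epoxidation of both E-trisubstituted olefins from the exposed outer faces of the crossed germacra-1(10),4-diene conformer, the sense in which costunolide-type germacrolides give their 1β,10α:4α,5β-diepoxides, should set (1R,10R) and (4R,5R); the butenolide and acrylate olefins are too electron-poor to react and the buffer suppresses transannular cyclization.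

**Compound list**
1 | geranyl acetate, (2E)-3,7-dimethylocta-2,6-dien-1-yl acetate | CC(C)=CCC/C(C)=C/COC(C)=O | starting material
2 | (2E,6E)-3,7-dimethyl-8-oxoocta-2,6-dien-1-yl acetate | O=C/C(C)=C/CC/C(C)=C/COC(C)=O | intermediate
3 | (2E,6E)-3,7-dimethylnona-2,6,8-trien-1-yl acetate | C=C/C(C)=C/CC/C(C)=C/COC(C)=O | intermediate
4 | (2E,6E)-3,7-dimethylnona-2,6,8-trien-1-ol | C=C/C(C)=C/CC/C(C)=C/CO | intermediate
5 | (2E,6E)-3,7-dimethylnona-2,6,8-trienal | C=C/C(C)=C/CC/C(C)=C/C=O | intermediate
6 | methyl propiolate | C#CC(=O)OC | starting material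
7 | methyl (4R,5E,9E)-4-hydroxy-6,10-dimethyldodeca-5,9,11-trien-2-ynoate | C=C/C(C)=C/CC/C(C)=C/[C@@H](O)C#CC(=O)OC | intermediate
8 | (5R)-3-(hydroxymethyl)-4-iodo-5-[(1E,5E)-2,6-dimethylocta-1,5,7-trien-1-yl]furan-2(5H)-one | C=C/C(C)=C/CC/C(C)=C/[C@H]1OC(=O)C(CO)=C1I | intermediate
9 | [(5R)-4-iodo-5-[(1E,5E)-2,6-dimethylocta-1,5,7-trien-1-yl]-2-oxo-2,5-dihydrofuran-3-yl]methyl acetate | C=C/C(C)=C/CC/C(C)=C/[C@H]1OC(=O)C(COC(C)=O)=C1I | intermediate
10 | [(5R)-5-[(1E,5E)-8-(9-borabicyclo[3.3.1]nonan-9-yl)-2,6-dimethylocta-1,5-dien-1-yl]-4-iodo-2-oxo-2,5-dihydrofuran-3-yl]methyl acetate | B1(C2CCCC1CCC2)CC/C(C)=C/CC/C(C)=C/[C@H]1OC(=O)C(COC(C)=O)=C1I | intermediate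
11 | [(5R)-5-[(1E,5E)-2,6-dimethyl-8-oxoocta-1,5-dien-1-yl]-4-iodo-2-oxo-2,5-dihydrofuran-3-yl]methyl acetate | O=CC/C(C)=C/CC/C(C)=C/[C@H]1OC(=O)C(COC(C)=O)=C1I | intermediate
12 | analogue of 11 with a dichlorochromium group (trivalent chromium) in place of iodine at C7 | O=CC/C(C)=C/CC/C(C)=C/[C@H]1OC(=O)C(COC(C)=O)=C1[Cr](Cl)Cl | intermediate
13 | [(4S,6E,10E,11aR)-4-hydroxy-6,10-dimethyl-2-oxo-2,4,5,8,9,11a-hexahydrocyclodeca[b]furan-3-yl]methyl acetate (6R,8S in germacrane numbering) | O[C@H]1C/C(C)=C/CC/C(C)=C/[C@H]2OC(=O)C(COC(C)=O)=C12 | intermediate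
14 | methyl 2-(hydroxymethyl)acrylate | C=C(CO)C(=O)OC | starting material
15 | methyl 2-{[(tert-butyldimethylsilyl)oxy]methyl}acrylate | C=C(CO[Si](C)(C)C(C)(C)C)C(=O)OC | intermediate
16 | 2-{[(tert-butyldimethylsilyl)oxy]methyl}acrylic acid | C=C(CO[Si](C)(C)C(C)(C)C)C(=O)O | intermediate
17 | (4S,6E,10E,11aR)-3-(acetoxymethyl)-6,10-dimethyl-2-oxo-2,4,5,8,9,11a-hexahydrocyclodeca[b]furan-4-yl 2-{[(tert-butyldimethylsilyl)oxy]methyl}prop-2-enoate | C=C(CO[Si](C)(C)C(C)(C)C)C(=O)O[C@H]1C/C(C)=C/CC/C(C)=C/[C@H]2OC(=O)C(COC(C)=O)=C12 | intermediate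
18 | (4S,6E,10E,11aR)-3-(acetoxymethyl)-6,10-dimethyl-2-oxo-2,4,5,8,9,11a-hexahydrocyclodeca[b]furan-4-yl 2-(hydroxymethyl)prop-2-enoate | C=C(CO)C(=O)O[C@H]1C/C(C)=C/CC/C(C)=C/[C@H]2OC(=O)C(COC(C)=O)=C12 | intermediate
19 | CNP0282791.1, (1R,4R,5R,6S,8S,10R)-13-acetoxy-1,10:4,5-diepoxy-8-[2-(hydroxymethyl)acryloyloxy]germacr-7(11)-en-12,6-olide | C=C(CO)C(=O)O[C@H]1C[C@@]2(C)O[C@@H]2CC[C@@]2(C)O[C@@H]2[C@H]2OC(=O)C(COC(C)=O)=C12 | target

**Step count**
Total: 12 steps. Longest linear sequence: 10 steps (steps 1–7 and 10–12; steps 8–9 make the side-chain acid).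

**Three steps most likely to fail**

Step 5 (iodo-aldol/lactonization). The alkene geometry of the tetrasubstituted iodo enoate and the use of formaldehyde on an internal ynoate are unproven. The fallback builds the same iodobutenolide by carbonylation and iodolactonization; it sets out from trienal 5 and returns at 9. Zinc–ProPhenol addition of propargyl acetate to 5 with the antipodal ligand gives the (4S)-propargylic alcohol F1. Methyl chloroformate and pyridine give the propargylic methyl carbonate F2. Pd(PPh3)4 under CO (1 atm) in MeOH/THF effects anti SN2′ oxidative addition of zerovalent palladium and methoxycarbonylation at C11, giving the 2,3-allenoate F3. I2 in MeCN/H2O then closes the lactone by anti iodolactonization (ester oxygen onto C6, iodine onto C7), transferring the allene axis to the 5R centre of 9. The 4S alcohol is needed because two anti steps relay the configuration.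

Step 7 (ring closure and C8 configuration). The diastereoselectivity at C8 cannot be predicted with confidence. If the cyclization of 11 gives mainly the C8 epimer F4, the material is used rather than discarded; the fallback returns at 17. Mitsunobu esterification of F4 with acid 16 (PPh3, DIAD, toluene, 0 °C) installs the side chain with inversion and replaces step 10.

Step 12 (double epoxidation). Facial selectivity rests on the macrocycle conformation, which the 7(11)-ene lactone may alter. The fallback uses reagent control in two stages; it sets out from 18 and returns at 19. Shi epoxidation with the D-fructose-derived ketone (KHSO5 as its triple salt with KHSO4 and K2SO4, K2CO3 buffer, MeCN/dimethoxymethane/H2O, 0 °C, 1.2 equiv oxidant) takes the more electron-rich C1=C10 olefin and gives the (1R,10R)-monoepoxide F5. A second Shi epoxidation with excess oxidant converts the C4=C5 olefin to the (4R,5R)-oxirane; this ketone gives R,R epoxides from E-trisubstituted olefins, which is the sense needed at both sites.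

**Further compounds**
F1 | step 5 | (4S,5E,9E)-4-hydroxy-6,10-dimethyldodeca-5,9,11-trien-2-yn-1-yl acetate | C=C/C(C)=C/CC/C(C)=C/[C@H](O)C#CCOC(C)=O
F2 | step 5 | (4S,5E,9E)-4-[(methoxycarbonyl)oxy]-6,10-dimethyldodeca-5,9,11-trien-2-yn-1-yl acetate | C=C/C(C)=C/CC/C(C)=C/[C@H](OC(=O)OC)C#CCOC(C)=O
F3 | step 5 | methyl (aR,5E,9E)-2-(acetoxymethyl)-6,10-dimethyldodeca-2,3,5,9,11-pentaenoate | COC(=O)C(COC(C)=O)=[C@]=C([H])/C=C(C)/CC/C=C(C)/C=C
F4 | step 7 | [(4R,6E,10E,11aR)-4-hydroxy-6,10-dimethyl-2-oxo-2,4,5,8,9,11a-hexahydrocyclodeca[b]furan-3-yl]methyl acetate (C8 epimer of 13) | O[C@@H]1C/C(C)=C/CC/C(C)=C/[C@H]2OC(=O)C(COC(C)=O)=C12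
F5 | step 12 | (1R,6R,8S,10R)-13-acetoxy-1,10-epoxy-8-[2-(hydroxymethyl)acryloyloxy]germacra-4E,7(11)-dien-12,6-olide | C=C(CO)C(=O)O[C@H]1C[C@@]2(C)O[C@@H]2CC/C(C)=C/[C@H]2OC(=O)C(COC(C)=O)=C12
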